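**Retrosynthetic overview**
- Target 22 ← cinnamate 21 by one global DIBAL-H reduction (enoate to allylic alcohol, four pivalates off); 21 ← aryl chloride 19 by Heck reaction with methyl acrylate.
- Key disconnections: the two aryl–C(benzylic) bonds (ring B–C3 of the A-ring dioxane, ring C–C3 of the B-ring dioxane). Each is made by a decatungstate-HAT/nickel radical C(sp3)–H arylation of a preformed, enantiopure 2-(pivaloyloxymethyl)-1,4-benzodioxane; the CH2OPiv-bearing stereocentre steers the aryl group trans.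
- Both dioxane rings are closed first, before any aryl–C bond: 3-chlorophenol → 4-chlorosalicylaldehyde → glycidyl ether → Baeyer–Villiger/6-exo epoxide opening. (S)-Glycidol gives the B-ring unit, (R)-glycidol the A-ring unit.
- Order of assembly: ring C bromide + B unit (radical arylation) → Cl of ring B converted to Br via Bpin → + A unit (radical arylation) → Cl of ring A becomes the propenol chain.

Assumption: a two-stage one-pot operation without isolation counts as one step; the C–H partner used in excess in steps 10 and 13 is recovered. "Pivalate" means 2,2-dimethylpropanoate.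

**Step 1**
Reactants: 1 catechol (benzene-1,2-diol)
Product: 2 4-bromobenzene-1,2-diol
Conditions: NBS (1.0 equiv), HBF4·OEt2 (10 mol%), MeCN, −30 °C to rt
Reagents that add atoms: N-bromosuccinimide, O=C1CCC(=O)N1Br
Why: Electrophilic aromatic bromination goes para to one hydroxyl (position 4), the 3/6 positions being ortho-hindered, and one equivalent of NBS at low temperature stops at the monobromide.

**Step 2**
Reactants: 2 4-bromobenzene-1,2-diol
Product: 3 4-bromo-1,2-phenylene bis(2,2-dimethylpropanoate)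
Conditions: PivCl (2.5 equiv), Et3N (3 equiv), DMAP (5 mol%), CH2Cl2, 0 °C to rt
Reagents that add atoms: pivaloyl chloride, CC(C)(C)C(=O)Cl
Why: DMAP-catalysed O-acylation masks the catechol as esters that lack abstractable C–H bonds, make the aryl bromide electron-poor for nickel, and fall off in the final hydride step.

**Step 3**
Reactants: 4 3-chlorophenol
Product: 5 4-chloro-2-hydroxybenzaldehyde
Conditions: MgCl2 (1.5 equiv), Et3N (3.75 equiv), (CH2O)n (6.75 equiv), MeCN, reflux; 1 M HCl work-up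
Reagents that add atoms: paraformaldehyde (as formaldehyde), C=O
Why: Magnesium-phenoxide-directed ortho-formylation (Casnati–Skattebøl) occurs only ortho to OH and at the less hindered ortho site (para to Cl), which differentiates the two future dioxane oxygens.

**Step 4**
Reactants: 5 4-chloro-2-hydroxybenzaldehyde; 6 (S)-glycidol [(2S)-oxiran-2-ylmethanol]
Product: 7 4-chloro-2-{[(2R)-oxiran-2-yl]methoxy}benzaldehyde
Conditions: PPh3, DIAD, THF, 0 °C to rt
Reagents that add atoms: none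
Why: Mitsunobu etherification of the acidic salicylaldehyde OH at the primary carbon of glycidol leaves the epoxide stereocentre untouched (the descriptor changes to R only through CIP priorities).

**Step 5**
Reactants: 7 4-chloro-2-{[(2R)-oxiran-2-yl]methoxy}benzaldehyde
Product: 9 [(2S)-6-chloro-2,3-dihydro-1,4-benzodioxin-2-yl]methanol, via aryl formate 8 (not isolated)
Conditions: mCPBA (1.5 equiv), CH2Cl2, rt; then K2CO3 (0.3 equiv), MeOH, rt
Reagents that add atoms: 3-chloroperbenzoic acid (mCPBA), OOC(=O)c1cccc(Cl)c1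
Why: Baeyer–Villiger (Dakin-type) oxidation of the ortho-alkoxybenzaldehyde gives formate 8, and its methanolysis frees the phenoxide para to Cl, which opens the epoxide 6-exo at the internal carbon with inversion to set C2 as S.

**Step 6**
Reactants: 9 [(2S)-6-chloro-2,3-dihydro-1,4-benzodioxin-2-yl]methanol
Product: 10 [(2R)-6-chloro-2,3-dihydro-1,4-benzodioxin-2-yl]methyl pivalate
Conditions: PivCl (1.3 equiv), Et3N, DMAP (cat.), CH2Cl2, 0 °C to rt
Reagents that add atoms: pivaloyl chloride, CC(C)(C)C(=O)Cl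
Why: Acylation removes the reactive carbinol O–H and deactivates the CH2–O hydrogens toward electrophilic HAT; the stereocentre is unchanged (R only by CIP priority change).

**Step 7**
Reactants: 5 4-chloro-2-hydroxybenzaldehyde; 11 (R)-glycidol [(2R)-oxiran-2-ylmethanol]
Product: 12 4-chloro-2-{[(2S)-oxiran-2-yl]methoxy}benzaldehyde
Conditions: PPh3, DIAD, THF, 0 °C to rt
Reagents that add atoms: none
Why: Same Mitsunobu etherification as step 4 in the enantiomeric series, with the stereocentre carried over from (R)-glycidol.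

**Step 8**
Reactants: 12 4-chloro-2-{[(2S)-oxiran-2-yl]methoxy}benzaldehyde
Product: 14 [(2R)-6-chloro-2,3-dihydro-1,4-benzodioxin-2-yl]methanol, via aryl formate 13 (not isolated)
Conditions: mCPBA (1.5 equiv), CH2Cl2, rt; then K2CO3 (0.3 equiv), MeOH, rt
Reagents that add atoms: 3-chloroperbenzoic acid (mCPBA), OOC(=O)c1cccc(Cl)c1
Why: Baeyer–Villiger oxidation, formate methanolysis and 6-exo epoxide opening with inversion as in step 5 set C2 as R.

**Step 9**
Reactants: 14 [(2R)-6-chloro-2,3-dihydro-1,4-benzodioxin-2-yl]methanol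
Product: 15 [(2S)-6-chloro-2,3-dihydro-1,4-benzodioxin-2-yl]methyl pivalate
Conditions: PivCl (1.3 equiv), Et3N, DMAP (cat.), CH2Cl2, 0 °C to rt
Reagents that add atoms: pivaloyl chloride, CC(C)(C)C(=O)Cl
Why: O-Acylation as in step 6, with the stereocentre untouched.

**Step 10**
Reactants: 3 4-bromo-1,2-phenylene bis(2,2-dimethylpropanoate); 10 [(2R)-6-chloro-2,3-dihydro-1,4-benzodioxin-2-yl]methyl pivalate (5 equiv, excess recovered)
Product: 16 {(2S,3S)-3-[3,4-bis(pivaloyloxy)phenyl]-6-chloro-2,3-dihydro-1,4-benzodioxin-2-yl}methyl pivalate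
Conditions: (Bu4N)4W10O32 (2 mol%), NiBr2·dtbbpy (10 mol%), K3PO4 (1.1 equiv), MeCN, 390 nm LEDs, rt
Reagents that add atoms: none
Why: Proposed new method: excited decatungstate abstracts the least hindered, hydridic O–CH2 hydrogen at C3 of 10 (C2–H is tertiary and inductively deactivated, the CH2OPiv hydrogens are acyloxy-deactivated), the α-aryloxyalkyl radical is captured by the aryl–nickel species from electron-poor bromide 3 (the electron-rich aryl chloride of 10 does not add to nickel), and reductive elimination from Ni(III) places the aryl group anti to the adjacent CH2OPiv, setting C3 as S (2,3-trans); the closest known reaction type is decatungstate/nickel C(sp3)–H arylation of cyclic ethers with aryl bromides, with the 1,2-trans induction seen in nickel arylations of α-heteroatom radicals next to a ring substituent.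

**Step 11**
Reactants: 16 {(2S,3S)-3-[3,4-bis(pivaloyloxy)phenyl]-6-chloro-2,3-dihydro-1,4-benzodioxin-2-yl}methyl pivalate
Product: 17 {(2S,3S)-3-[3,4-bis(pivaloyloxy)phenyl]-6-(4,4,5,5-tetramethyl-1,3,2-dioxaborolan-2-yl)-2,3-dihydro-1,4-benzodioxin-2-yl}methyl pivalate
Conditions: B2pin2 (1.5 equiv), XPhos Pd G2 (2 mol%), XPhos (2 mol%), KOAc (3 equiv), 1,4-dioxane, 100 °C
Reagents that add atoms: bis(pinacolato)diboron, CC1(C)OB(OC1(C)C)B1OC(C)(C)C(C)(C)O1
Why: Miyaura borylation with a Pd/biarylphosphine catalyst activates the electron-rich aryl chloride that served as an inert placeholder in step 10, and KOAc at 100 °C leaves esters and stereocentres alone.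

**Step 12**
Reactants: 17 (the aryl pinacol boronate from step 11)
Product: 18 {(2S,3S)-3-[3,4-bis(pivaloyloxy)phenyl]-6-bromo-2,3-dihydro-1,4-benzodioxin-2-yl}methyl pivalate
Conditions: CuBr2 (3 equiv), MeOH/THF/H2O, 70 °C
Reagents that add atoms: copper(II) bromide, [Cu+2].[Br-].[Br-]
Why: Copper(II)-mediated ipso-bromodeboronation gives an aryl bromide that adds to nickel far faster than the aryl chloride of the next C–H partner, while the benzylic ether next to an electron-poor aryl ring resists the HBr formed.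

**Step 13**
Reactants: 18 {(2S,3S)-3-[3,4-bis(pivaloyloxy)phenyl]-6-bromo-2,3-dihydro-1,4-benzodioxin-2-yl}methyl pivalate; 15 [(2S)-6-chloro-2,3-dihydro-1,4-benzodioxin-2-yl]methyl pivalate (5 equiv, excess recovered)
Product: 19 {(2R,3R)-3-[(2S,3S)-3-[3,4-bis(pivaloyloxy)phenyl]-2-(pivaloyloxymethyl)-2,3-dihydro-1,4-benzodioxin-6-yl]-6-chloro-2,3-dihydro-1,4-benzodioxin-2-yl}methyl pivalate
Conditions: (Bu4N)4W10O32 (2 mol%), NiBr2·dtbbpy (10 mol%), K3PO4 (1.1 equiv), MeCN, 390 nm LEDs, rt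
Reagents that add atoms: none
Why: Proposed new method: the same HAT/nickel manifold as step 10, in which nickel selects C–Br of 18 over C–Cl of 15, the tertiary benzylic C–H bonds of 18 are hindered and sit on an electron-poor aryl ring so HAT falls on the O–CH2 of the excess 15, and aryl delivery anti to CH2OPiv sets the new C3 as R (2,3-trans); the closest known reaction type is decatungstate/nickel C(sp3)–H arylation of cyclic ethers with aryl bromides.

**Step 14**
Reactants: 19 (the bis-dioxane aryl chloride from step 13); 20 methyl acrylate (2 equiv)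
Product: 21 methyl (E)-3-{(2R,3R)-3-[(2S,3S)-3-[3,4-bis(pivaloyloxy)phenyl]-2-(pivaloyloxymethyl)-2,3-dihydro-1,4-benzodioxin-6-yl]-2-(pivaloyloxymethyl)-2,3-dihydro-1,4-benzodioxin-6-yl}prop-2-enoate
Conditions: Pd2(dba)3 (2.5 mol%), [HP(t-Bu)3]BF4 (10 mol%), Cy2NMe (1.5 equiv), 1,4-dioxane, 110 °C
Reagents that add atoms: none
Why: Mizoroki–Heck reaction of an electron-rich aryl chloride under Pd/P(t-Bu)3 catalysis, where syn-insertion and syn-β-hydride elimination give the E-enoate only.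

**Step 15**
Reactants: 21 (the E-enoate from step 14)
Product: 22 (E)-3-{(2R,3R)-3-[(2S,3S)-3-(3,4-dihydroxyphenyl)-2-(hydroxymethyl)-2,3-dihydro-1,4-benzodioxin-6-yl]-2-(hydroxymethyl)-2,3-dihydro-1,4-benzodioxin-6-yl}prop-2-en-1-ol
Conditions: DIBAL-H (15 equiv), CH2Cl2/THF, −78 to 0 °C; degassed Rochelle salt work-up
Reagents that add atoms: none
Why: DIBAL-H reduces the enoate 1,2 to the (E)-allylic alcohol and cleaves the two alkyl and two aryl pivalates in the same operation, without touching the aryl ethers or the four stereocentres.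

**Compound list**
1 | catechol (benzene-1,2-diol) | Oc1ccccc1O | starting material
2 | 4-bromobenzene-1,2-diol | Oc1ccc(Br)cc1O | intermediate
3 | 4-bromo-1,2-phenylene bis(2,2-dimethylpropanoate) | CC(C)(C)C(=O)Oc1ccc(Br)cc1OC(=O)C(C)(C)C | intermediate
4 | 3-chlorophenol | Oc1cccc(Cl)c1 | starting material
5 | 4-chloro-2-hydroxybenzaldehyde | O=Cc1ccc(Cl)cc1O | intermediate
6 | (S)-glycidol | OC[C@H]1CO1 | starting material
7 | 4-chloro-2-{[(2R)-oxiran-2-yl]methoxy}benzaldehyde | O=Cc1ccc(Cl)cc1OC[C@H]1CO1 | intermediate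
8 | 4-chloro-2-{[(2R)-oxiran-2-yl]methoxy}phenyl formate | O=COc1ccc(Cl)cc1OC[C@H]1CO1 | intermediate
9 | [(2S)-6-chloro-2,3-dihydro-1,4-benzodioxin-2-yl]methanol | Clc1ccc2c(c1)OC[C@H](CO)O2 | intermediate
10 | [(2R)-6-chloro-2,3-dihydro-1,4-benzodioxin-2-yl]methyl pivalate | Clc1ccc2c(c1)OC[C@H](COC(=O)C(C)(C)C)O2 | intermediate
11 | (R)-glycidol | OC[C@@H]1CO1 | starting material
12 | 4-chloro-2-{[(2S)-oxiran-2-yl]methoxy}benzaldehyde | O=Cc1ccc(Cl)cc1OC[C@@H]1CO1 | intermediate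
13 | 4-chloro-2-{[(2S)-oxiran-2-yl]methoxy}phenyl formate | O=COc1ccc(Cl)cc1OC[C@@H]1CO1 | intermediate
14 | [(2R)-6-chloro-2,3-dihydro-1,4-benzodioxin-2-yl]methanol | Clc1ccc2c(c1)OC[C@@H](CO)O2 | intermediate
15 | [(2S)-6-chloro-2,3-dihydro-1,4-benzodioxin-2-yl]methyl pivalate | Clc1ccc2c(c1)OC[C@@H](COC(=O)C(C)(C)C)O2 | intermediate
16 | {(2S,3S)-3-[3,4-bis(pivaloyloxy)phenyl]-6-chloro-2,3-dihydro-1,4-benzodioxin-2-yl}methyl pivalate | Clc1ccc2c(c1)O[C@@H](c1ccc(OC(=O)C(C)(C)C)c(OC(=O)C(C)(C)C)c1)[C@H](COC(=O)C(C)(C)C)O2 | intermediate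
17 | {(2S,3S)-3-[3,4-bis(pivaloyloxy)phenyl]-6-(4,4,5,5-tetramethyl-1,3,2-dioxaborolan-2-yl)-2,3-dihydro-1,4-benzodioxin-2-yl}methyl pivalate | CC1(C)OB(OC1(C)C)c1ccc2c(c1)O[C@@H](c1ccc(OC(=O)C(C)(C)C)c(OC(=O)C(C)(C)C)c1)[C@H](COC(=O)C(C)(C)C)O2 | intermediate
18 | {(2S,3S)-3-[3,4-bis(pivaloyloxy)phenyl]-6-bromo-2,3-dihydro-1,4-benzodioxin-2-yl}methyl pivalate | Brc1ccc2c(c1)O[C@@H](c1ccc(OC(=O)C(C)(C)C)c(OC(=O)C(C)(C)C)c1)[C@H](COC(=O)C(C)(C)C)O2 | intermediate
19 | {(2R,3R)-3-[(2S,3S)-3-[3,4-bis(pivaloyloxy)phenyl]-2-(pivaloyloxymethyl)-2,3-dihydro-1,4-benzodioxin-6-yl]-6-chloro-2,3-dihydro-1,4-benzodioxin-2-yl}methyl pivalate | Clc1ccc2c(c1)O[C@H](c1ccc3c(c1)O[C@@H](c1ccc(OC(=O)C(C)(C)C)c(OC(=O)C(C)(C)C)c1)[C@H](COC(=O)C(C)(C)C)O3)[C@@H](COC(=O)C(C)(C)C)O2 | intermediate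
20 | methyl acrylate | C=CC(=O)OC | starting material
21 | methyl (E)-3-{(2R,3R)-3-[(2S,3S)-3-[3,4-bis(pivaloyloxy)phenyl]-2-(pivaloyloxymethyl)-2,3-dihydro-1,4-benzodioxin-6-yl]-2-(pivaloyloxymethyl)-2,3-dihydro-1,4-benzodioxin-6-yl}prop-2-enoate | COC(=O)/C=C/c1ccc2c(c1)O[C@H](c1ccc3c(c1)O[C@@H](c1ccc(OC(=O)C(C)(C)C)c(OC(=O)C(C)(C)C)c1)[C@H](COC(=O)C(C)(C)C)O3)[C@@H](COC(=O)C(C)(C)C)O2 | intermediate
22 | (E)-3-{(2R,3R)-3-[(2S,3S)-3-(3,4-dihydroxyphenyl)-2-(hydroxymethyl)-2,3-dihydro-1,4-benzodioxin-6-yl]-2-(hydroxymethyl)-2,3-dihydro-1,4-benzodioxin-6-yl}prop-2-en-1-ol | OC/C=C/c1ccc2c(c1)O[C@H](c1ccc3c(c1)O[C@@H](c1ccc(O)c(O)c1)[C@H](CO)O3)[C@@H](CO)O2 | target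

**Step count**
Total: 15 steps. Longest linear sequence: 10 steps (3, 4, 5, 6, 10, 11, 12, 13, 14, 15).

**Three steps most likely to fail, with fallbacks**

Step 10 (first radical C–H arylation: HAT site selectivity and trans/cis ratio are unproven on this ring). The fallback is a polar, stereospecific double-inversion route that sets out from 3, uses 5, and comes back at 16. Bromide 3 is borylated (B2pin2, Pd(dppf)Cl2, KOAc) to 4-(4,4,5,5-tetramethyl-1,3,2-dioxaborolan-2-yl)-1,2-phenylene dipivalate F1. Suzuki–Miyaura coupling with (E)-3-iodoprop-2-en-1-ol (CsF, THF/H2O) gives the cinnamyl alcohol 4-[(E)-3-hydroxyprop-1-enyl]-1,2-phenylene dipivalate F2. Sharpless epoxidation with D-(−)-DIPT gives the (2R,3R)-epoxy alcohol F3. Phenol 5 opens the epoxide at the benzylic carbon with inversion (Cs2CO3, DMF) to give the (1S,2R)-aryloxy diol F4. Pivaloylation of the primary hydroxyl gives the mono-pivalate F5. Baeyer–Villiger oxidation (mCPBA) gives the aryl formate F6, which Et3N/MeOH cleaves to the phenol F7. An intramolecular Mitsunobu etherification with inversion at the secondary carbinol closes the trans-dioxane and delivers 16.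

Step 13 (second radical C–H arylation: slower oxidative addition of the electron-rich bromide 18 and possible HAT at its benzylic C–H bonds). The fallback is the same polar logic on ring B; it sets out from boronate 17, uses 5, and comes back at 19. Suzuki–Miyaura coupling of 17 with (E)-3-iodoprop-2-en-1-ol gives the ring-B cinnamyl alcohol F8. Sharpless epoxidation with L-(+)-DIPT gives the (2S,3S)-epoxy alcohol F9. Benzylic opening by phenol 5 with inversion gives the (1R,2S)-aryloxy diol F10. Primary pivaloylation gives the mono-pivalate F11. Baeyer–Villiger oxidation gives the aryl formate F12, and methanolysis gives the phenol F13. Mitsunobu ring closure with inversion at the carbinol gives 19.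

Step 14 (Heck reaction of an electron-rich aryl chloride on a large substrate at 110 °C). The fallback reverses the polarity of the coupling; it sets out from 19 and comes back at 21. Pd/XPhos-catalysed borylation of 19 with B2pin2 gives the ring-A aryl pinacol boronate F14, and Suzuki–Miyaura coupling with methyl (E)-3-iodoacrylate (Pd(dppf)Cl2, CsF, THF/H2O, 45 °C) gives 21 with the E geometry carried over from the vinyl iodide.

**Further compounds**
F1 | step 10 | 4-(4,4,5,5-tetramethyl-1,3,2-dioxaborolan-2-yl)-1,2-phenylene bis(2,2-dimethylpropanoate) | CC1(C)OB(OC1(C)C)c1ccc(OC(=O)C(C)(C)C)c(OC(=O)C(C)(C)C)c1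
F2 | step 10 | 4-[(E)-3-hydroxyprop-1-en-1-yl]-1,2-phenylene bis(2,2-dimethylpropanoate) | OC/C=C/c1ccc(OC(=O)C(C)(C)C)c(OC(=O)C(C)(C)C)c1
F3 | step 10 | 4-[(2R,3R)-3-(hydroxymethyl)oxiran-2-yl]-1,2-phenylene bis(2,2-dimethylpropanoate) | OC[C@H]1O[C@@H]1c1ccc(OC(=O)C(C)(C)C)c(OC(=O)C(C)(C)C)c1
F4 | step 10 | 4-[(1S,2R)-1-(5-chloro-2-formylphenoxy)-2,3-dihydroxypropyl]-1,2-phenylene bis(2,2-dimethylpropanoate) | O=Cc1ccc(Cl)cc1O[C@@H](c1ccc(OC(=O)C(C)(C)C)c(OC(=O)C(C)(C)C)c1)[C@@H](CO)O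
F5 | step 10 | (2R,3S)-3-[3,4-bis(pivaloyloxy)phenyl]-3-(5-chloro-2-formylphenoxy)-2-hydroxypropyl pivalate | O=Cc1ccc(Cl)cc1O[C@@H](c1ccc(OC(=O)C(C)(C)C)c(OC(=O)C(C)(C)C)c1)[C@@H](COC(=O)C(C)(C)C)O
F6 | step 10 | (2R,3S)-3-[3,4-bis(pivaloyloxy)phenyl]-3-[5-chloro-2-(formyloxy)phenoxy]-2-hydroxypropyl pivalate | O=COc1ccc(Cl)cc1O[C@@H](c1ccc(OC(=O)C(C)(C)C)c(OC(=O)C(C)(C)C)c1)[C@@H](COC(=O)C(C)(C)C)O
F7 | step 10 | (2R,3S)-3-[3,4-bis(pivaloyloxy)phenyl]-3-(5-chloro-2-hydroxyphenoxy)-2-hydroxypropyl pivalate | Oc1ccc(Cl)cc1O[C@@H](c1ccc(OC(=O)C(C)(C)C)c(OC(=O)C(C)(C)C)c1)[C@@H](COC(=O)C(C)(C)C)O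
F8 | step 13 | {(2S,3S)-3-[3,4-bis(pivaloyloxy)phenyl]-6-[(E)-3-hydroxyprop-1-en-1-yl]-2,3-dihydro-1,4-benzodioxin-2-yl}methyl pivalate | OC/C=C/c1ccc2c(c1)O[C@@H](c1ccc(OC(=O)C(C)(C)C)c(OC(=O)C(C)(C)C)c1)[C@H](COC(=O)C(C)(C)C)O2
F9 | step 13 | {(2S,3S)-3-[3,4-bis(pivaloyloxy)phenyl]-6-[(2S,3S)-3-(hydroxymethyl)oxiran-2-yl]-2,3-dihydro-1,4-benzodioxin-2-yl}methyl pivalate | OC[C@@H]1O[C@H]1c1ccc2c(c1)O[C@@H](c1ccc(OC(=O)C(C)(C)C)c(OC(=O)C(C)(C)C)c1)[C@H](COC(=O)C(C)(C)C)O2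
F10 | step 13 | {(2S,3S)-3-[3,4-bis(pivaloyloxy)phenyl]-6-[(1R,2S)-1-(5-chloro-2-formylphenoxy)-2,3-dihydroxypropyl]-2,3-dihydro-1,4-benzodioxin-2-yl}methyl pivalate | O=Cc1ccc(Cl)cc1O[C@H](c1ccc2c(c1)O[C@@H](c1ccc(OC(=O)C(C)(C)C)c(OC(=O)C(C)(C)C)c1)[C@H](COC(=O)C(C)(C)C)O2)[C@H](CO)O
F11 | step 13 | {(2S,3S)-3-[3,4-bis(pivaloyloxy)phenyl]-6-[(1R,2S)-1-(5-chloro-2-formylphenoxy)-2-hydroxy-3-(pivaloyloxy)propyl]-2,3-dihydro-1,4-benzodioxin-2-yl}methyl pivalate | O=Cc1ccc(Cl)cc1O[C@H](c1ccc2c(c1)O[C@@H](c1ccc(OC(=O)C(C)(C)C)c(OC(=O)C(C)(C)C)c1)[C@H](COC(=O)C(C)(C)C)O2)[C@H](COC(=O)C(C)(C)C)O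
F12 | step 13 | {(2S,3S)-3-[3,4-bis(pivaloyloxy)phenyl]-6-[(1R,2S)-1-[5-chloro-2-(formyloxy)phenoxy]-2-hydroxy-3-(pivaloyloxy)propyl]-2,3-dihydro-1,4-benzodioxin-2-yl}methyl pivalate | O=COc1ccc(Cl)cc1O[C@H](c1ccc2c(c1)O[C@@H](c1ccc(OC(=O)C(C)(C)C)c(OC(=O)C(C)(C)C)c1)[C@H](COC(=O)C(C)(C)C)O2)[C@H](COC(=O)C(C)(C)C)O
F13 | step 13 | {(2S,3S)-3-[3,4-bis(pivaloyloxy)phenyl]-6-[(1R,2S)-1-(5-chloro-2-hydroxyphenoxy)-2-hydroxy-3-(pivaloyloxy)propyl]-2,3-dihydro-1,4-benzodioxin-2-yl}methyl pivalate | Oc1ccc(Cl)cc1O[C@H](c1ccc2c(c1)O[C@@H](c1ccc(OC(=O)C(C)(C)C)c(OC(=O)C(C)(C)C)c1)[C@H](COC(=O)C(C)(C)C)O2)[C@H](COC(=O)C(C)(C)C)O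
F14 | step 14 | {(2R,3R)-3-[(2S,3S)-3-[3,4-bis(pivaloyloxy)phenyl]-2-(pivaloyloxymethyl)-2,3-dihydro-1,4-benzodioxin-6-yl]-6-(4,4,5,5-tetramethyl-1,3,2-dioxaborolan-2-yl)-2,3-dihydro-1,4-benzodioxin-2-yl}methyl pivalate | CC1(C)OB(OC1(C)C)c1ccc2c(c1)O[C@H](c1ccc3c(c1)O[C@@H](c1ccc(OC(=O)C(C)(C)C)c(OC(=O)C(C)(C)C)c1)[C@H](COC(=O)C(C)(C)C)O3)[C@@H](COC(=O)C(C)(C)C)O2
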